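**Retrosynthetic overview**
1. Target ⇒ caffeate C=C and ester C–O: Knoevenagel–Doebner condensation of malonic half-ester 11 with 3,4-dihydroxybenzaldehyde; 11 ⇐ allylic alcohol 9 + Meldrum's acid (no protecting groups).
2. 9 ⇐ Wittig methylenation of hydroxy-cyclopentanone 8.
3. 8 ⇐ one cationic cascade on monocyclic hydroxy ketone 5: C7–C11 ring closure (Prins), 1,2-methyl shift C7→C6, 1,2-methyl shift C11→C7 ending in the ketone. This is the ring closure and the two methyl shifts of the bisabolyl → cuprenyl → trichodienyl-type cation sequence.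
4. 5 ⇐ alkoxide-tethered ene reaction of trans-carveol 2 with methyl vinyl ketone; 2 ⇐ CBS reduction of (R)-carvone.
5. Ring order: the cyclohexene ring is bought as (R)-carvone; the cyclopentane is the only ring formed (step 3).

Assumption: atom labels follow biogenetic numbering (C2 carbinol carbon; C6 ring carbon that becomes the ring quaternary centre; C7 its exocyclic neighbour; C8–C10 chain CH2 groups; C11 ketone carbon, later the methylidene-bearing carbon). Steps 2 and 3 are untested proposals, and their stereochemical outcome rests on a delivery model, not on precedent.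

**Step 1**
Reactants: 1 (R)-(−)-carvone
Product: 2 (1S,5R)-2-methyl-5-(prop-1-en-2-yl)cyclohex-2-en-1-ol (trans-carveol)
Conditions: (R)-Me-CBS (15 mol%), catecholborane (1.5 equiv), toluene, −78 °C; aq. NaOH work-up
Reagents that add atoms: none
Why: Corey–Bakshi–Shibata 1,2-reduction; the 2-methyl-enone binds with its alkenyl arm as the large group, so the catalyst (not the remote C5 centre) sets the carbinol as S, which places OH trans to the isopropenyl group, and catecholborane at −78 °C leaves both C=C bonds alone.

**Step 2**
Reactants: 2 trans-carveol; 3 methyl vinyl ketone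
Product: 5 (Z)-6-[(5S)-5-hydroxy-4-methylcyclohex-3-en-1-ylidene]heptan-2-one, via aluminium alkoxide 4 (not isolated)
Conditions: Me2AlCl (1.1 equiv), CH2Cl2, −78 °C; then 3 (1.5 equiv), −78 → −30 °C; cold 1 M HCl
Reagents that add atoms: none
Why: Proposed new method: the pseudo-axial O–Al(Me)Cl of 4 acts as an internal Lewis acid that binds the enone and delivers its β-carbon to the isopropenyl CH2 on the ring face carrying O2; the axial C6–H is 1,3-diaxial to that oxygen and is the allylic hydrogen nearest the tethered enolate, so its transfer gives the tetrasubstituted C6=C7 olefin, and because the new chain is still tied to O2 through aluminium it ends cis to the CH2 bearing the carbinol (Z); no new stereocentre is formed and C2 is untouched; the closest known reactions are alkylaluminium halide-promoted ene reactions of methyl vinyl ketone with 1,1-disubstituted alkenes (zwitterion, then 1,5-proton transfer) and Lewis acid catalysis by alkoxyaluminium chlorides.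

**Step 3**
Reactants: 5 (Z)-hydroxy ketone
Product: 8 (2R)-2-[(1S,5S)-5-hydroxy-1,4-dimethylcyclohex-3-en-1-yl]-2-methylcyclopentan-1-one, via dichloroaluminium alkoxide 6 (not isolated), via aluminate zwitterion 7 (not isolated)
Conditions: MeAlCl2 (2.2 equiv), CH2Cl2, −78 → −20 °C; cold 1 M HCl
Reagents that add atoms: none
Why: Proposed new method: the C2–O–AlCl2 group of 6 (reinforced by the second equivalent) binds the side-chain ketone and delivers C11 to C7 on the face syn to O2 in a 5-exo Prins closure, giving 7 with a tertiary cation at C6 and the C11 methyl cis to the C7 methyl; the C7 methyl then migrates to C6 anti to the new C7–C11 bond (methyl trans, cyclopentyl cis to O2, which fixes C6), and the C11 methyl follows suprafacially into the vacated site at C7 as the alkoxide collapses to the ketone (semipinacol sink, which fixes C7 from the Z geometry and the C11 configuration); the same ring closure and the same two 1,2-methyl shifts occur in the biosynthesis of this skeleton, and the closest known laboratory reactions are alkylaluminium halide-promoted Prins cyclizations of olefinic carbonyl compounds that continue by consecutive 1,2-shifts to a carbonyl when two equivalents of Lewis acid suppress proton loss.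

**Step 4**
Reactants: 8 hydroxy-cyclopentanone
Product: 9 (1S,5S)-2,5-dimethyl-5-[(1S)-1-methyl-2-methylidenecyclopentyl]cyclohex-2-en-1-ol
Conditions: Ph3PCH3Br (4 equiv), KOt-Bu (3.8 equiv), toluene, 90 °C
Reagents that add atoms: methyltriphenylphosphonium bromide, C[P+](c1ccccc1)(c1ccccc1)c1ccccc1.[Br-]
Why: Wittig methylenation with excess salt-free ylide (the first equivalent only deprotonates the OH); the quaternary α-carbon cannot epimerize, and this methylenation is the usual last step in syntheses of the parent diene skeleton.

**Step 5**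
Reactants: 9 allylic alcohol; 10 Meldrum's acid
Product: 11 3-{[(1S,5S)-2,5-dimethyl-5-[(1S)-1-methyl-2-methylidenecyclopentyl]cyclohex-2-en-1-yl]oxy}-3-oxopropanoic acid
Conditions: toluene, 100 °C, 4 h
Reagents that add atoms: none
Why: Alcoholysis of Meldrum's acid gives the malonic half-ester with loss of acetone; O-acylation proceeds with retention at C2 and needs neither base nor coupling agent, so both olefins are left alone.

**Step 6**
Reactants: 11 malonic half-ester; 12 3,4-dihydroxybenzaldehyde
Product: 14 (1S,5S)-2,5-dimethyl-5-[(1S)-1-methyl-2-methylidenecyclopentyl]cyclohex-2-en-1-yl (2E)-3-(3,4-dihydroxyphenyl)prop-2-enoate, via arylidenemalonic half-ester 13 (not isolated)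
Conditions: pyridine, piperidine (0.2 equiv), 55 °C, Ar
Reagents that add atoms: none
Why: Knoevenagel condensation followed by Doebner decarboxylation gives the (E)-cinnamate directly, tolerates the free catechol, and touches no stereocentre.

**Compound list**
1 | (R)-(−)-carvone, (5R)-2-methyl-5-(prop-1-en-2-yl)cyclohex-2-en-1-one | C=C(C)[C@@H]1CC=C(C)C(=O)C1 | starting material
2 | (1S,5R)-2-methyl-5-(prop-1-en-2-yl)cyclohex-2-en-1-ol (trans-carveol) | C=C(C)[C@@H]1CC=C(C)[C@@H](O)C1 | intermediate
3 | methyl vinyl ketone (but-3-en-2-one) | C=CC(C)=O | starting material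
4 | chloro(methyl)aluminium alkoxide of 2 | C=C(C)[C@@H]1CC=C(C)[C@@H](O[Al](C)Cl)C1 | intermediate
5 | (Z)-6-[(5S)-5-hydroxy-4-methylcyclohex-3-en-1-ylidene]heptan-2-one | CC(=O)CCC/C(C)=C1/CC=C(C)[C@@H](O)C1 | intermediate
6 | dichloroaluminium alkoxide of 5 | CC(=O)CCC/C(C)=C1/CC=C(C)[C@@H](O[Al](Cl)Cl)C1 | intermediate
7 | aluminate zwitterion: ring-closed C6 carbocation with O2–AlCl2–O11 bridge | C[C@@]1(O[Al-]2(Cl)Cl)CCC[C@]1(C)[C+]1CC=C(C)[C@@H](O2)C1 | intermediate
8 | (2R)-2-[(1S,5S)-5-hydroxy-1,4-dimethylcyclohex-3-en-1-yl]-2-methylcyclopentan-1-one | O=C1CCC[C@]1(C)[C@@]1(C)CC=C(C)[C@@H](O)C1 | intermediate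
9 | (1S,5S)-2,5-dimethyl-5-[(1S)-1-methyl-2-methylidenecyclopentyl]cyclohex-2-en-1-ol | C=C1CCC[C@]1(C)[C@@]1(C)CC=C(C)[C@@H](O)C1 | intermediate
10 | Meldrum's acid (2,2-dimethyl-1,3-dioxane-4,6-dione) | CC1(C)OC(=O)CC(=O)O1 | starting material
11 | 3-{[(1S,5S)-2,5-dimethyl-5-[(1S)-1-methyl-2-methylidenecyclopentyl]cyclohex-2-en-1-yl]oxy}-3-oxopropanoic acid | C=C1CCC[C@]1(C)[C@@]1(C)CC=C(C)[C@@H](OC(=O)CC(=O)O)C1 | intermediate
12 | 3,4-dihydroxybenzaldehyde | O=Cc1ccc(O)c(O)c1 | starting material
13 | (2E)-2-carboxy-3-(3,4-dihydroxyphenyl)prop-2-enoate of 9 (arylidenemalonic half-ester) | C=C1CCC[C@]1(C)[C@@]1(C)CC=C(C)[C@@H](OC(=O)/C(=C/c2ccc(O)c(O)c2)C(=O)O)C1 | intermediate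
14 | (1S,5S)-2,5-dimethyl-5-[(1S)-1-methyl-2-methylidenecyclopentyl]cyclohex-2-en-1-yl (2E)-3-(3,4-dihydroxyphenyl)prop-2-enoate | C=C1CCC[C@]1(C)[C@@]1(C)CC=C(C)[C@@H](OC(=O)/C=C/c2ccc(O)c(O)c2)C1 | target

**Step count and risks**
Total steps: 6. Longest linear sequence: 6.

The three steps most likely to fail, in order of risk:

Step 3. The C6 cation can lose a proton (the resulting cyclohexadienol would aromatize), be captured by chloride or by O11 (oxetane formation, then carbonyl–olefin metathesis), or ring-expand. The C7 configuration also depends on the delivery model and on geometrically pure (Z)-5, because the E isomer would lead to the C7 epimer. The fallback sets out from 5 and changes how the cation is generated. The ketone is masked as the dimethyl ketal (1S,5Z)-5-(6,6-dimethoxyheptan-2-ylidene)-2-methylcyclohex-2-en-1-ol F3 (HC(OMe)3, PPTS, MeOH). The ketal is then ionized with TMSOTf and 2,6-di-tert-butyl-4-methylpyridine in CH2Cl2 at −78 °C. This oxocarbenium-initiated Prins–pinacol sequence uses the same ring closure and the same two methyl shifts, ends in an O-methyl oxocarbenium that is hydrolysed on work-up, and comes back to the route at 8. It removes chloride and the strong aluminium Lewis acid, but gives up the internal delivery, so the facial selectivity would have to be re-examined.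

Step 2. The proton may be taken from the methyl group instead of C6–H, or the reaction may run intermolecularly without geometry control. The fallback sets out from 2 and separates bond formation from olefin placement. The ordinary intermolecular ene reaction (EtAlCl2 2 equiv, methyl vinyl ketone, CH2Cl2, −78 °C) should give the exo-methylene adduct 6-[(1R,5S)-5-hydroxy-4-methylcyclohex-3-en-1-yl]hept-6-en-2-one F1. The 1,1-disubstituted double bond is then moved into the tetrasubstituted position by hydrogen-atom-transfer isomerization (cobalt–salen catalyst, PhSiH3). This gives 5 together with (E)-6-[(5S)-5-hydroxy-4-methylcyclohex-3-en-1-ylidene]heptan-2-one F2, which is removed on AgNO3-impregnated silica, and the fallback comes back to the route at 5.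

Step 4. The ketone lies between a quaternary carbon and a ring CH2, and the ylide may enolize it toward C10 instead of adding. The fallback sets out from 8 and uses a Peterson olefination. Addition of Me3SiCH2Li/CeCl3 (THF, −78 °C) gives the β-hydroxysilane (1R,2R)-2-[(1S,5S)-5-hydroxy-1,4-dimethylcyclohex-3-en-1-yl]-2-methyl-1-[(trimethylsilyl)methyl]cyclopentan-1-ol F4. Elimination with KH in THF then comes back to the route at 9.

**Further compounds**
F1 | step 2 | 6-[(1R,5S)-5-hydroxy-4-methylcyclohex-3-en-1-yl]hept-6-en-2-one | CC(=O)CCCC(=C)[C@@H]1CC=C(C)[C@@H](O)C1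
F2 | step 2 | (E)-6-[(5S)-5-hydroxy-4-methylcyclohex-3-en-1-ylidene]heptan-2-one | CC(=O)CCC/C(C)=C1\CC=C(C)[C@@H](O)C1
F3 | step 3 | (1S,5Z)-5-(6,6-dimethoxyheptan-2-ylidene)-2-methylcyclohex-2-en-1-ol | COC(C)(OC)CCC/C(C)=C1/CC=C(C)[C@@H](O)C1
F4 | step 4 | (1R,2R)-2-[(1S,5S)-5-hydroxy-1,4-dimethylcyclohex-3-en-1-yl]-2-methyl-1-[(trimethylsilyl)methyl]cyclopentan-1-ol | C[Si](C)(C)C[C@@]1(O)CCC[C@]1(C)[C@@]1(C)CC=C(C)[C@@H](O)C1
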